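The route builds the six-membered β-ring (C1–C6, carotenoid numbering; primed atoms are in the ε-ring) by a polar [4+2] annulation. A 2-silyloxy-4-methoxydiene supplies C2–C5 with O3 and the C5 methyl; isopropylidene Meldrum's acid supplies the gem-dimethyl C1 and C6. C1–C2 and C5–C6 form in one operation, and acid then expels methanol. The step exploits the 1,3-placement of the C3 oxygen and the C5 methyl and the quaternary C1 next to C6. The resulting keto ester serves both end groups: enantiomeric CBS reductions set C3 and C3′, and a base shift makes C5=C6. A furan masks the C8–C11 keto-enal, and Wittig couplings with the C10 dialdehyde assemble the polyene.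

Key step: step 2

Remark on the chemistry: the keto ester of step 3 is racemic at its ester-bearing carbon. For the β-ring that centre is erased in step 5. For the ε-ring only the trans hydroxy ester of step 11 is carried on, and its cis C1 epimer is removed by chromatography. New C=C bonds from the Wittig steps are assumed to equilibrate thermally to E.

Step 1
Reactants: 1 (3E)-4-methoxypent-3-en-2-one
Product: 3 (3E)-4-methoxy-2-[(trimethylsilyl)oxy]penta-1,3-diene, via lithium enolate 2 (not isolated)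
Conditions: LiN(i-Pr)2, THF, −78 °C; Me3SiCl, −78 → 0 °C; distillation
Reagents that add atoms: chlorotrimethylsilane, C[Si](C)(C)Cl
Why: Kinetic α′-deprotonation of the vinylogous ester at the acetyl methyl and O-silylation (silyl enol ether formation) should give the Danishefsky-type diene with the 3E geometry retained.

Step 2
Reactants: 3 (3E)-4-methoxy-2-[(trimethylsilyl)oxy]penta-1,3-diene; 4 2,2-dimethyl-5-(propan-2-ylidene)-1,3-dioxane-4,6-dione (isopropylidene Meldrum's acid)
Product: 6 3,3,7,11,11-pentamethyl-2,4-dioxaspiro[5.5]undec-7-ene-1,5,9-trione, via cycloadduct 5 (not isolated)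
Conditions: toluene, 25 → 60 °C; then 0.5 M HCl, THF, 0 → 25 °C
Reagents that add atoms: none
Why: Polar, asynchronous [4+2] cycloaddition (Diels–Alder reaction of a Danishefsky-type 1-alkoxy-3-silyloxydiene with an alkylidene Meldrum's acid, in the stepwise limit a Mukaiyama–Michael addition followed by ring closure): the terminal CH2 of 3 (C2) attacks the CMe2 carbon of 4 (C1), and the Meldrum's-stabilised carbon (C6) then bonds to the methoxy-bearing diene terminus (C5). The single six-membered ring closes as the second σ-bond of the cycloaddition (a 6-endo-trig attack on the silyloxy-oxocarbenium in the stepwise picture), and any open-chain Michael adduct or O-closed hetero-Diels–Alder isomer is expected to converge on the same carbocycle under the acidic work-up by addition–elimination at C5. The only stereocentre created (C5 of 5) is racemic and is destroyed when acid hydrolyses the silyl enol ether and expels methanol, so no stereocontrol is required. The step needs regioselectivity, which matched polarity secures: C2 is the most nucleophilic diene carbon and the β-carbon of 4 its only electrophilic site, so the gem-dimethyl carbon ends next to C6. Methanol is lost by β-elimination across C4–C5 because C6 is quaternary, which places the enone at C3/C4=C5 and leaves the new C5–C6 σ-bond for later conversion into the ring double bond.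

Step 3
Reactants: 6 3,3,7,11,11-pentamethyl-2,4-dioxaspiro[5.5]undec-7-ene-1,5,9-trione
Product: 9 methyl 2,6,6-trimethyl-4-oxocyclohex-2-ene-1-carboxylate (racemic), via half-ester carboxylate 7 (not isolated), via sodium dienolate 8 (not isolated)
Conditions: NaOMe (1.1 equiv), MeOH, 0 → 50 °C; then AcOH
Reagents that add atoms: sodium methoxide, [Na+].[O-]C
Why: Methoxide opens the Meldrum's acid ring with loss of acetone, the vinylogous β-keto carboxylate decarboxylates, and protonation of the dienolate should give the ketone-conjugated enone ester (Meldrum's acid alcoholysis–decarboxylation), whose new ester-bearing centre is racemic.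

Step 4
Reactants: 9 methyl 2,6,6-trimethyl-4-oxocyclohex-2-ene-1-carboxylate (racemic)
Product: 10 methyl (4S)-4-hydroxy-2,6,6-trimethylcyclohex-2-ene-1-carboxylate (both C1 epimers, carried on together)
Conditions: (3aR)-1-methyl-3,3-diphenyltetrahydro-1H,3H-pyrrolo[1,2-c][1,3,2]oxazaborole [(R)-Me-CBS, 0.2 equiv], catecholborane, toluene, −78 °C; then MeOH, pH 7 buffer
Reagents that add atoms: none
Why: Corey–Bakshi–Shibata reduction, in which the catalyst binds the ketone with the alkenyl arm as the large group and delivers hydride to one face, should set the carbinol centre as 4S (the future C3, R in the target), while the ester-bearing centre stays mixed and is erased in step 5.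

Step 5
Reactants: 10 methyl (4S)-4-hydroxy-2,6,6-trimethylcyclohex-2-ene-1-carboxylate
Product: 11 methyl (4R)-4-hydroxy-2,6,6-trimethylcyclohex-1-ene-1-carboxylate
Conditions: NaOMe (0.3 equiv), MeOH, 65 °C
Reagents that add atoms: none
Why: A base-catalysed prototropic shift through the ester dienolate (deconjugated-to-conjugated ester isomerisation under thermodynamic control) should move the alkene into the tetrasubstituted C5=C6 position, so both C1 epimers converge while the carbinol centre is untouched and changes its descriptor only through the CIP priorities.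

Step 6
Reactants: 11 methyl (4R)-4-hydroxy-2,6,6-trimethylcyclohex-1-ene-1-carboxylate
Product: 12 (1R)-4-(hydroxymethyl)-3,5,5-trimethylcyclohex-3-en-1-ol
Conditions: i-Bu2AlH (3.5 equiv), CH2Cl2, −78 → 0 °C; aq. potassium sodium tartrate
Reagents that add atoms: none
Why: 1,2-Reduction of the conjugated ester by the aluminium hydride (ester-to-alcohol reduction) should give the allylic alcohol, the secondary alkoxide being inert.

Step 7
Reactants: 12 (1R)-4-(hydroxymethyl)-3,5,5-trimethylcyclohex-3-en-1-ol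
Product: 13 (1R)-4-(bromomethyl)-3,5,5-trimethylcyclohex-3-en-1-ol
Conditions: N-bromosuccinimide (1.5 equiv), Me2S (1.8 equiv), CH2Cl2, −20 → 0 °C
Reagents that add atoms: N-bromosuccinimide, O=C1CCC(=O)N1Br
Why: Corey–Kim halogenation should convert only the allylic primary alcohol into the bromide through its alkoxysulfonium ion and return the saturated secondary alcohol unchanged on work-up.

Step 8
Reactants: 13 (1R)-4-(bromomethyl)-3,5,5-trimethylcyclohex-3-en-1-ol; 14 furan-3-ylmethanol
Product: 16 (1R)-4-{[3-(hydroxymethyl)furan-2-yl]methyl}-3,5,5-trimethylcyclohex-3-en-1-ol, via dilithio furan 15 (not isolated)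
Conditions: 14 (2.5 equiv), n-BuLi (5.0 equiv), THF, −78 → 0 °C; then 13, −78 → 25 °C; aq. NH4Cl
Reagents that add atoms: none
Why: Alkoxide-directed ortho-lithiation of 14 at C2 of the furan and SN2 alkylation by the primary allylic bromide should form C7–C8, with SN2′ attack blocked by the fully substituted C5 and one equivalent of 15 absorbing the hydroxyl proton of 13.

Step 9
Reactants: 16 (1R)-4-{[3-(hydroxymethyl)furan-2-yl]methyl}-3,5,5-trimethylcyclohex-3-en-1-ol
Product: 17 tert-butyl{[2-({(4R)-4-[(tert-butyldimethylsilyl)oxy]-2,6,6-trimethylcyclohex-1-en-1-yl}methyl)furan-3-yl]methoxy}dimethylsilane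
Conditions: t-BuMe2SiCl (2.5 equiv), imidazole, DMF, 25 °C
Reagents that add atoms: tert-butyldimethylsilyl chloride, CC(C)(C)[Si](C)(C)Cl
Why: Imidazole-promoted silylation (silyl ether protection) should cap both hydroxyls.

Step 10
Reactants: 17 tert-butyl{[2-({(4R)-4-[(tert-butyldimethylsilyl)oxy]-2,6,6-trimethylcyclohex-1-en-1-yl}methyl)furan-3-yl]methoxy}dimethylsilane
Product: 19 (2E)-3-{[(tert-butyldimethylsilyl)oxy]methyl}-5-{(4R)-4-[(tert-butyldimethylsilyl)oxy]-2,6,6-trimethylcyclohex-1-en-1-yl}-4-oxopent-2-enal, via Z keto-enal 18 (not isolated)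
Conditions: N-bromosuccinimide (1.05 equiv), NaHCO3, acetone–H2O (10:1), −20 °C; then pyridine, 25 °C
Reagents that add atoms: water, O
Why: Oxidative furan ring opening (bromonium attack, hydration, loss of HBr) should unmask the C8 ketone and C11 aldehyde as the Z keto-enal, which pyridine equilibrates to the E isomer with C8 and C11 trans, the furan being far more nucleophilic than the shielded tetrasubstituted ring alkene.

Step 11
Reactants: 9 methyl 2,6,6-trimethyl-4-oxocyclohex-2-ene-1-carboxylate (racemic)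
Product: 20 methyl (1R,4R)-4-hydroxy-2,6,6-trimethylcyclohex-2-ene-1-carboxylate (trans)
Conditions: (3aS)-1-methyl-3,3-diphenyltetrahydro-1H,3H-pyrrolo[1,2-c][1,3,2]oxazaborole [(S)-Me-CBS, 0.2 equiv], catecholborane, toluene, −78 °C; then MeOH, pH 7 buffer; chromatography on silica gel
Reagents that add atoms: none
Why: Corey–Bakshi–Shibata reduction with the enantiomeric catalyst should set the carbinol as 4R (the future C3′) in both enantiomers of racemic 9, so the trans product 20 (1R, the future C6′) arises from the (1R) enantiomer alone and is freed by chromatography from the cis (1S,4R) epimer that the (1S) enantiomer gives.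

Step 12
Reactants: 20 methyl (1R,4R)-4-hydroxy-2,6,6-trimethylcyclohex-2-ene-1-carboxylate
Product: 21 (1R,4R)-4-hydroxy-2,6,6-trimethylcyclohex-2-ene-1-carbaldehyde
Conditions: i-Bu2AlH (2.3 equiv), toluene, −78 °C; MeOH at −78 °C; aq. potassium sodium tartrate
Reagents that add atoms: none
Why: Partial reduction of the hindered ester (ester-to-aldehyde reduction) should stop at the aldehyde because the tetrahedral aluminium hemiacetal is stable at −78 °C, and the neutral work-up avoids epimerisation at C1.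

Step 13
Reactants: 21 (1R,4R)-4-hydroxy-2,6,6-trimethylcyclohex-2-ene-1-carbaldehyde; 22 1-(triphenylphosphoranylidene)propan-2-one
Product: 23 (3E)-4-[(1R,4R)-4-hydroxy-2,6,6-trimethylcyclohex-2-en-1-yl]but-3-en-2-one [(3R,6R)-3-hydroxy-α-ionone]
Conditions: toluene, 90 °C
Reagents that add atoms: none
Why: Wittig olefination with the stabilised ylide should give the E enone under base-free conditions that preserve the epimerisable C1 (C6′) centre.

Step 14
Reactants: 23 (3E)-4-[(1R,4R)-4-hydroxy-2,6,6-trimethylcyclohex-2-en-1-yl]but-3-en-2-one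
Product: 24 (1E)-1-[(1R,4R)-4-hydroxy-2,6,6-trimethylcyclohex-2-en-1-yl]-3-methylpenta-1,4-dien-3-ol (both C3 epimers)
Conditions: CH2=CHMgBr (3 equiv), THF, −20 → 0 °C; aq. NH4Cl
Reagents that add atoms: vinylmagnesium bromide, C=C[Mg]Br
Why: 1,2-Addition of the vinyl Grignard reagent to the enone carbonyl (Grignard addition) should give the tertiary bis-allylic alcohol, whose new carbinol centre is lost in step 15.

Step 15
Reactants: 24 (1E)-1-[(1R,4R)-4-hydroxy-2,6,6-trimethylcyclohex-2-en-1-yl]-3-methylpenta-1,4-dien-3-ol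
Product: 25 [(2E,4E)-5-[(1R,4R)-4-hydroxy-2,6,6-trimethylcyclohex-2-en-1-yl]-3-methylpenta-2,4-dien-1-yl]triphenylphosphonium bromide
Conditions: PPh3·HBr, MeOH, 0 → 25 °C
Reagents that add atoms: triphenylphosphine hydrobromide, [Br-].[PH+](c1ccccc1)(c1ccccc1)c1ccccc1
Why: Ionisation of the tertiary bis-allylic alcohol and capture of the pentadienyl cation by triphenylphosphine at its primary terminus (the vinyl-ionol to phosphonium salt conversion, an SN1-type allylic transposition) should give the C15 Wittig salt, the ring allylic alcohol ionising far less readily.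

Step 16
Reactants: 25 [(2E,4E)-5-[(1R,4R)-4-hydroxy-2,6,6-trimethylcyclohex-2-en-1-yl]-3-methylpenta-2,4-dien-1-yl]triphenylphosphonium bromide; 26 (2E,4E,6E)-2,7-dimethylocta-2,4,6-trienedial
Product: 28 (2E,4E,6E,8E,10E,12E)-13-[(1R,4R)-4-hydroxy-2,6,6-trimethylcyclohex-2-en-1-yl]-2,7,11-trimethyltrideca-2,4,6,8,10,12-hexaenal, via ylide 27 (not isolated)
Conditions: 26 (2 equiv), NaOMe (1.1 equiv), CH2Cl2–MeOH, −10 → 25 °C, slow addition of the ylide; then n-heptane, 90 °C
Reagents that add atoms: none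
Why: Wittig olefination of one aldehyde group of the dialdehyde used in excess should form C11′=C12′, and heating equilibrates the new bond to E.

Step 17
Reactants: 28 (2E,4E,6E,8E,10E,12E)-13-[(1R,4R)-4-hydroxy-2,6,6-trimethylcyclohex-2-en-1-yl]-2,7,11-trimethyltrideca-2,4,6,8,10,12-hexaenal
Product: 29 (2E,4E,6E,8E,10E,12E)-13-[(1R,4R)-4-hydroxy-2,6,6-trimethylcyclohex-2-en-1-yl]-2,7,11-trimethyltrideca-2,4,6,8,10,12-hexaen-1-ol
Conditions: NaBH4, MeOH–CH2Cl2, 0 °C
Reagents that add atoms: none
Why: Chemoselective 1,2-reduction of the polyenal by borohydride (carbonyl reduction) should give the primary polyenyl alcohol.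

Step 18
Reactants: 29 (2E,4E,6E,8E,10E,12E)-13-[(1R,4R)-4-hydroxy-2,6,6-trimethylcyclohex-2-en-1-yl]-2,7,11-trimethyltrideca-2,4,6,8,10,12-hexaen-1-ol
Product: 30 [(2E,4E,6E,8E,10E,12E)-13-[(1R,4R)-4-hydroxy-2,6,6-trimethylcyclohex-2-en-1-yl]-2,7,11-trimethyltrideca-2,4,6,8,10,12-hexaen-1-yl]triphenylphosphonium bromide
Conditions: PPh3·HBr, MeOH–CH2Cl2, 0 → 25 °C
Reagents that add atoms: triphenylphosphine hydrobromide, [Br-].[PH+](c1ccccc1)(c1ccccc1)c1ccccc1
Why: The same SN1-type phosphonium salt formation as in step 15 should apply, the polyenyl cation being captured at C12 while the isolated ring allylic alcohol stays intact.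

Step 19
Reactants: 30 [(2E,4E,6E,8E,10E,12E)-13-[(1R,4R)-4-hydroxy-2,6,6-trimethylcyclohex-2-en-1-yl]-2,7,11-trimethyltrideca-2,4,6,8,10,12-hexaen-1-yl]triphenylphosphonium bromide; 19 (2E)-3-{[(tert-butyldimethylsilyl)oxy]methyl}-5-{(4R)-4-[(tert-butyldimethylsilyl)oxy]-2,6,6-trimethylcyclohex-1-en-1-yl}-4-oxopent-2-enal
Product: 32 (3R,3′R,6′R)-3,19-bis[(tert-butyldimethylsilyl)oxy]-3′-hydroxy-7,8-dihydro-β,ε-caroten-8-one, via ylide 31 (not isolated)
Conditions: 1,2-epoxybutane, EtOH, 75 °C, dark, argon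
Reagents that add atoms: none
Why: Wittig olefination under neutral conditions (the epoxide scavenges HBr) should form C11=C12, since the aldehyde of 19 reacts far faster than its hindered cross-conjugated ketone, the acidic C7 methylene is not exposed to strong base, and heating brings the new bond to E.

Step 20
Reactants: 32 (3R,3′R,6′R)-3,19-bis[(tert-butyldimethylsilyl)oxy]-3′-hydroxy-7,8-dihydro-β,ε-caroten-8-one
Product: 33 (3R,3′R,6′R)-3,3′,19-trihydroxy-7,8-dihydro-β,ε-caroten-8-one (siphonaxanthin, CNP0183826.2)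
Conditions: Bu4NF, AcOH (1:1, 4 equiv each), THF, 25 °C, dark
Reagents that add atoms: none
Why: Fluoride-mediated cleavage of both silyl ethers (desilylation), buffered with acetic acid, should leave the β,γ-unsaturated enone, the allylic C3′ alcohol and the polyene intact.

Compound list
1 | (3E)-4-methoxypent-3-en-2-one | CO/C(C)=C/C(C)=O | starting material
2 | lithium (3E)-4-methoxypenta-1,3-dien-2-olate | [Li]OC(=C)/C=C(\C)OC | intermediate
3 | (3E)-4-methoxy-2-[(trimethylsilyl)oxy]penta-1,3-diene | C=C(O[Si](C)(C)C)/C=C(\C)OC | intermediate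
4 | 2,2-dimethyl-5-(propan-2-ylidene)-1,3-dioxane-4,6-dione | CC(C)=C1C(=O)OC(C)(C)OC1=O | starting material
5 | 7-methoxy-3,3,7,11,11-pentamethyl-9-[(trimethylsilyl)oxy]-2,4-dioxaspiro[5.5]undec-8-ene-1,5-dione (racemic) | COC1(C)C=C(O[Si](C)(C)C)CC(C)(C)C12C(=O)OC(C)(C)OC2=O | intermediate
6 | 3,3,7,11,11-pentamethyl-2,4-dioxaspiro[5.5]undec-7-ene-1,5,9-trione | CC1=CC(=O)CC(C)(C)C12C(=O)OC(C)(C)OC2=O | intermediate
7 | sodium 1-(methoxycarbonyl)-2,6,6-trimethyl-4-oxocyclohex-2-ene-1-carboxylate | COC(=O)C1(C([O-])=O)C(C)=CC(=O)CC1(C)C.[Na+] | intermediate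
8 | sodium 4-(methoxycarbonyl)-3,5,5-trimethylcyclohexa-1,3-dien-1-olate | COC(=O)C1=C(C)C=C([O-])CC1(C)C.[Na+] | intermediate
9 | methyl 2,6,6-trimethyl-4-oxocyclohex-2-ene-1-carboxylate (racemic) | COC(=O)C1C(C)=CC(=O)CC1(C)C | intermediate
10 | methyl (4S)-4-hydroxy-2,6,6-trimethylcyclohex-2-ene-1-carboxylate (C1 epimers) | COC(=O)C1C(C)=C[C@@H](O)CC1(C)C | intermediate
11 | methyl (4R)-4-hydroxy-2,6,6-trimethylcyclohex-1-ene-1-carboxylate | COC(=O)C1=C(C)C[C@@H](O)CC1(C)C | intermediate
12 | (1R)-4-(hydroxymethyl)-3,5,5-trimethylcyclohex-3-en-1-ol | OCC1=C(C)C[C@@H](O)CC1(C)C | intermediate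
13 | (1R)-4-(bromomethyl)-3,5,5-trimethylcyclohex-3-en-1-ol | BrCC1=C(C)C[C@@H](O)CC1(C)C | intermediate
14 | furan-3-ylmethanol | OCc1ccoc1 | starting material
15 | lithium (2-lithiofuran-3-yl)methanolate | [Li]OCc1ccoc1[Li] | intermediate
16 | (1R)-4-{[3-(hydroxymethyl)furan-2-yl]methyl}-3,5,5-trimethylcyclohex-3-en-1-ol | OCc1ccoc1CC1=C(C)C[C@@H](O)CC1(C)C | intermediate
17 | tert-butyl{[2-({(4R)-4-[(tert-butyldimethylsilyl)oxy]-2,6,6-trimethylcyclohex-1-en-1-yl}methyl)furan-3-yl]methoxy}dimethylsilane | CC(C)(C)[Si](C)(C)OCc1ccoc1CC1=C(C)C[C@@H](O[Si](C)(C)C(C)(C)C)CC1(C)C | intermediate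
18 | (2Z)-3-{[(tert-butyldimethylsilyl)oxy]methyl}-5-{(4R)-4-[(tert-butyldimethylsilyl)oxy]-2,6,6-trimethylcyclohex-1-en-1-yl}-4-oxopent-2-enal | O=C/C=C(/CO[Si](C)(C)C(C)(C)C)C(=O)CC1=C(C)C[C@@H](O[Si](C)(C)C(C)(C)C)CC1(C)C | intermediate
19 | (2E)-3-{[(tert-butyldimethylsilyl)oxy]methyl}-5-{(4R)-4-[(tert-butyldimethylsilyl)oxy]-2,6,6-trimethylcyclohex-1-en-1-yl}-4-oxopent-2-enal | O=C/C=C(\CO[Si](C)(C)C(C)(C)C)C(=O)CC1=C(C)C[C@@H](O[Si](C)(C)C(C)(C)C)CC1(C)C | intermediate
20 | methyl (1R,4R)-4-hydroxy-2,6,6-trimethylcyclohex-2-ene-1-carboxylate | CC1=C[C@H](O)CC(C)(C)[C@H]1C(=O)OC | intermediate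
21 | (1R,4R)-4-hydroxy-2,6,6-trimethylcyclohex-2-ene-1-carbaldehyde | CC1=C[C@H](O)CC(C)(C)[C@H]1C=O | intermediate
22 | 1-(triphenylphosphoranylidene)propan-2-one | CC(=O)C=P(c1ccccc1)(c1ccccc1)c1ccccc1 | starting material
23 | (3E)-4-[(1R,4R)-4-hydroxy-2,6,6-trimethylcyclohex-2-en-1-yl]but-3-en-2-one | CC1=C[C@H](O)CC(C)(C)[C@H]1/C=C/C(C)=O | intermediate
24 | (1E)-1-[(1R,4R)-4-hydroxy-2,6,6-trimethylcyclohex-2-en-1-yl]-3-methylpenta-1,4-dien-3-ol (C3 epimers) | CC1=C[C@H](O)CC(C)(C)[C@H]1/C=C/C(C)(O)C=C | intermediate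
25 | [(2E,4E)-5-[(1R,4R)-4-hydroxy-2,6,6-trimethylcyclohex-2-en-1-yl]-3-methylpenta-2,4-dien-1-yl]triphenylphosphonium bromide | CC1=C[C@H](O)CC(C)(C)[C@H]1/C=C/C(C)=C/C[P+](c1ccccc1)(c1ccccc1)c1ccccc1.[Br-] | intermediate
26 | (2E,4E,6E)-2,7-dimethylocta-2,4,6-trienedial | O=C/C(C)=C/C=C/C=C(C)/C=O | starting material
27 | C15 ylide: (1R,4R)-3,5,5-trimethyl-4-[(1E,3E)-3-methyl-5-(triphenylphosphoranylidene)penta-1,3-dien-1-yl]cyclohex-2-en-1-ol | CC1=C[C@H](O)CC(C)(C)[C@H]1/C=C/C(C)=C/C=P(c1ccccc1)(c1ccccc1)c1ccccc1 | intermediate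
28 | (2E,4E,6E,8E,10E,12E)-13-[(1R,4R)-4-hydroxy-2,6,6-trimethylcyclohex-2-en-1-yl]-2,7,11-trimethyltrideca-2,4,6,8,10,12-hexaenal | CC1=C[C@H](O)CC(C)(C)[C@H]1/C=C/C(C)=C/C=C/C(C)=C/C=C/C=C(C)/C=O | intermediate
29 | (2E,4E,6E,8E,10E,12E)-13-[(1R,4R)-4-hydroxy-2,6,6-trimethylcyclohex-2-en-1-yl]-2,7,11-trimethyltrideca-2,4,6,8,10,12-hexaen-1-ol | CC1=C[C@H](O)CC(C)(C)[C@H]1/C=C/C(C)=C/C=C/C(C)=C/C=C/C=C(C)/CO | intermediate
30 | [(2E,4E,6E,8E,10E,12E)-13-[(1R,4R)-4-hydroxy-2,6,6-trimethylcyclohex-2-en-1-yl]-2,7,11-trimethyltrideca-2,4,6,8,10,12-hexaen-1-yl]triphenylphosphonium bromide | CC1=C[C@H](O)CC(C)(C)[C@H]1/C=C/C(C)=C/C=C/C(C)=C/C=C/C=C(C)/C[P+](c1ccccc1)(c1ccccc1)c1ccccc1.[Br-] | intermediate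
31 | C25 ylide: (1R,4R)-3,5,5-trimethyl-4-[(1E,3E,5E,7E,9E,11E)-3,7,12-trimethyl-13-(triphenylphosphoranylidene)trideca-1,3,5,7,9,11-hexaen-1-yl]cyclohex-2-en-1-ol | CC1=C[C@H](O)CC(C)(C)[C@H]1/C=C/C(C)=C/C=C/C(C)=C/C=C/C=C(C)/C=P(c1ccccc1)(c1ccccc1)c1ccccc1 | intermediate
32 | (3R,3′R,6′R)-3,19-bis[(tert-butyldimethylsilyl)oxy]-3′-hydroxy-7,8-dihydro-β,ε-caroten-8-one | CC1=C[C@H](O)CC(C)(C)[C@H]1/C=C/C(C)=C/C=C/C(C)=C/C=C/C=C(C)/C=C/C=C(\CO[Si](C)(C)C(C)(C)C)C(=O)CC1=C(C)C[C@@H](O[Si](C)(C)C(C)(C)C)CC1(C)C | intermediate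
33 | (3R,3′R,6′R)-3,3′,19-trihydroxy-7,8-dihydro-β,ε-caroten-8-one (siphonaxanthin) | CC1=C[C@H](O)CC(C)(C)[C@H]1/C=C/C(C)=C/C=C/C(C)=C/C=C/C=C(C)/C=C/C=C(\CO)C(=O)CC1=C(C)C[C@@H](O)CC1(C)C | target

Step count
Total: 20 steps. Longest linear sequence: 13 steps (steps 1–3, 11–18, 19, 20).

Steps most likely to fail

Step 2. The ring closure joins a fully substituted diene terminus to a quaternary carbon flanked by the gem-dimethyl carbon, so the reaction may stall after the first C–C bond or lose the diene to hydrolysis. The fallback sets out from 4 and comes back at 6. (3E)-2-[(Trimethylsilyl)oxy]penta-1,3-diene F1, made from commercial (3E)-pent-3-en-2-one with LiN(i-Pr)2 and Me3SiCl, has an unhindered E-methyl terminus and should undergo a normal thermal Diels–Alder reaction with 4 (toluene, 80 °C), forming the same two ring bonds. This gives 3,3,7,11,11-pentamethyl-9-[(trimethylsilyl)oxy]-2,4-dioxaspiro[5.5]undec-8-ene-1,5-dione F2. Saegusa–Ito dehydrogenation of this silyl enol ether with Pd(OAc)2 in MeCN then installs the C4=C5 enone and delivers 6.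

Step 10. Electrophilic bromine may also attack the tetrasubstituted ring alkene, and the Z-to-E equilibration of the trisubstituted keto-enal may stay incomplete. The fallback sets out from 17 and comes back at 19. Controlled-potential anodic oxidation of 17 in MeOH (carbon anode, Et4NOTs, 2,6-lutidine, −20 °C) should oxidise only the furan, which has the lower oxidation potential. This gives the bis-acetal tert-butyl{[2,5-dimethoxy-2-({(4R)-4-[(tert-butyldimethylsilyl)oxy]-2,6,6-trimethylcyclohex-1-en-1-yl}methyl)-2,5-dihydrofuran-3-yl]methoxy}dimethylsilane F3. Mild hydrolysis (pyridinium p-toluenesulfonate, wet acetone, 0 °C) followed by pyridine then releases and equilibrates the keto-enal to 19.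

Step 8. Proton transfer and 1,4-elimination of HBr from the hindered allylic bromide may outrun substitution by the strongly basic furyllithium. The fallback sets out from 14 (with 13) and comes back at 16. The dianion 15 is quenched with Bu3SnCl to give [2-(tributylstannyl)furan-3-yl]methanol F4. This is joined to 13 by a Stille cross-coupling (tris(dibenzylideneacetone)dipalladium Pd2(dba)3, tri(2-furyl)phosphine, THF, 50 °C) under neutral conditions that should tolerate both free hydroxyls and give 16.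

Further compounds
F1 | step 2 | (3E)-2-[(trimethylsilyl)oxy]penta-1,3-diene | C=C(O[Si](C)(C)C)/C=C/C
F2 | step 2 | 3,3,7,11,11-pentamethyl-9-[(trimethylsilyl)oxy]-2,4-dioxaspiro[5.5]undec-8-ene-1,5-dione | CC1C=C(O[Si](C)(C)C)CC(C)(C)C12C(=O)OC(C)(C)OC2=O
F3 | step 10 | tert-butyl{[2,5-dimethoxy-2-({(4R)-4-[(tert-butyldimethylsilyl)oxy]-2,6,6-trimethylcyclohex-1-en-1-yl}methyl)-2,5-dihydrofuran-3-yl]methoxy}dimethylsilane | COC1C=C(CO[Si](C)(C)C(C)(C)C)C(CC2=C(C)C[C@@H](O[Si](C)(C)C(C)(C)C)CC2(C)C)(OC)O1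
F4 | step 8 | [2-(tributylstannyl)furan-3-yl]methanol | CCCC[Sn](CCCC)(CCCC)c1occc1CO
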